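The route rests on opening ring B of the 1-aryl-1,2-dihydronaphthalene at C1–C2 and C3=C4 (C1 aryl-bearing CH, C2 CH–CH2OAc, C3 C–CHO, C4 vinylic CH). The aryl-conjugated 3-formyl alkene beside the diarylmethine C1 is read as the dehydrated adduct of a hydroxy-o-quinodimethane (C4, C4a, C8a and C1 on ring A) and a C2=C3 enal. An achiral 2-benzylbenzaldehyde is therefore photoenolised and trapped by the iminium ion of (E)-4-acetoxybut-2-enal under a chiral secondary amine: one operation forms both C–C bonds, closes ring B, sets C1 and C2 and, after loss of water, leaves the enal. Benzyl ethers mask the two phenols and are cleaved last.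

Key step: step 4

Assumption: 4-(benzyloxy)-3-methoxybenzyl chloride and 4-(benzyloxy)-2-bromo-5-methoxybenzaldehyde are bought as catalogue O-benzylvanillin derivatives.

Step 1
Reactants: 1 (Z)-but-2-ene-1,4-diyl diacetate; 2 (E)-but-2-enal (crotonaldehyde, 5 equiv)
Product: 3 (E)-4-oxobut-2-en-1-yl acetate
Conditions: second-generation Hoveyda–Grubbs catalyst RuCl2(H2IMes)(=CH-C6H4-2-Oi-Pr) (2 mol %), CH2Cl2, 40 °C
Reagents that add atoms: none
Why: Olefin cross-metathesis in which the internal cis-diacetate supplies two acetoxyethylidene units, excess crotonaldehyde and loss of volatile but-2-ene drive the exchange, and the conjugated enal should form as the E isomer under thermodynamic control.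

Step 2
Reactants: 4 1-(benzyloxy)-4-(chloromethyl)-2-methoxybenzene (4-(benzyloxy)-3-methoxybenzyl chloride)
Product: 5 2-[4-(benzyloxy)-3-methoxybenzyl]-4,4,5,5-tetramethyl-1,3,2-dioxaborolane
Conditions: B2pin2, Pd(dba)2 (3 mol %), P(4-MeOC6H4)3 (6 mol %), KOAc, toluene, 50 °C
Reagents that add atoms: bis(pinacolato)diboron, CC1(C)OB(OC1(C)C)B1OC(C)(C)C(C)(C)O1
Why: Miyaura borylation of a benzylic chloride, in which oxidative addition of the C–Cl bond to zerovalent palladium, acetate-assisted transmetalation with the diboron and reductive elimination should give the benzylboronate while the benzyl and methyl ethers stay inert.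

Step 3
Reactants: 5 2-[4-(benzyloxy)-3-methoxybenzyl]-4,4,5,5-tetramethyl-1,3,2-dioxaborolane; 6 4-(benzyloxy)-2-bromo-5-methoxybenzaldehyde
Product: 7 4-(benzyloxy)-2-[4-(benzyloxy)-3-methoxybenzyl]-5-methoxybenzaldehyde
Conditions: Pd(dppf)Cl2·CH2Cl2 (5 mol %), K2CO3, 1,4-dioxane/H2O, 90 °C
Reagents that add atoms: none
Why: Suzuki–Miyaura C(sp2)–C(sp3) coupling in which the ortho-formyl group speeds oxidative addition of the aryl bromide, the benzylboron partner has no β-hydrogen to lose, and the free aldehyde is tolerated.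

Step 4
Reactants: 7 4-(benzyloxy)-2-[4-(benzyloxy)-3-methoxybenzyl]-5-methoxybenzaldehyde; 3 (E)-4-oxobut-2-en-1-yl acetate (3 equiv)
Product: 10 [(1S,2R)-7-(benzyloxy)-1-[4-(benzyloxy)-3-methoxyphenyl]-3-formyl-6-methoxy-1,2-dihydronaphthalen-2-yl]methyl acetate, via photoenol 8 (not isolated), via β-hydroxy aldehyde 9 (not isolated)
Conditions: (R)-2-[diphenyl(trimethylsilyloxy)methyl]pyrrolidine (20 mol %), PhCO2H (20 mol %), degassed toluene, 365 nm LED, 0 °C; then lamp off, 25 °C
Reagents that add atoms: none
Why: Proposed new method: 365 nm light should turn 7, by triplet 1,5-hydrogen transfer from the doubly benzylic CH2, into the (E,E)-hydroxy-o-quinodimethane 8 (the Z-hydroxy isomer reverts to 7), whose aryl-bearing terminus (future C1) is the nucleophilic end of a dienol, while 3 is held as the E-iminium ion of the (R)-prolinol ether; C1 adds to the iminium β-carbon (future C2), the resulting enamine carbon (C3) closes onto the carbonyl carbon (C4), and the β-hydroxy aldehyde 9 loses one molecule of water through its enamine (E1cB) to give the arene-conjugated enal 10. The closest known reactions are the photoenolization/Diels–Alder reaction of 2-benzylbenzaldehydes with electron-poor alkenes, the light-driven amine-catalysed β-benzylation of enals by photoenols of 2-alkylbenzophenones, and the thermal amine-catalysed Michael/aldol condensation of 2-(nitromethyl)benzaldehydes with enals to 1,2-dihydronaphthalene-3-carbaldehydes; new is their merger on a 2-benzylbenzaldehyde. Ring B closes as a formal [4+2] cycloaddition (diene C4=C4a–C8a=C1, dienophile C2=C3), the second bond being a 6-(enolexo)-exo-trig aldol closure if the process is stepwise. C2 is set by the catalyst, whose diphenyl(silyloxy)methyl group blocks one face of the iminium ion so that the (R)-amine should give (2R); C1 is set relative to C2 by the endo arrangement of the iminium unit under the diene with the aryl group pointing outward, which places aryl and CH2OAc trans and gives (1S). The step needs regiocontrol, secured by the matched polarity of the dienol terminus and the iminium β-carbon, and it needs the iminium path to outrun racemic addition to free 3, secured by the far higher electrophilicity of the iminium ion, the low stationary concentration of 8 and the low temperature.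

Step 5
Reactants: 10 [(1S,2R)-7-(benzyloxy)-1-[4-(benzyloxy)-3-methoxyphenyl]-3-formyl-6-methoxy-1,2-dihydronaphthalen-2-yl]methyl acetate
Product: 11 [(1S,2R)-3-formyl-7-hydroxy-1-(4-hydroxy-3-methoxyphenyl)-6-methoxy-1,2-dihydronaphthalen-2-yl]methyl acetate (CNP0549177.1)
Conditions: BCl3 (4 equiv), C6HMe5 (6 equiv), CH2Cl2, −78 °C; then aq. NaHCO3
Reagents that add atoms: none
Why: Lewis-acid cleavage of aryl benzyl ethers with a non-Lewis-basic cation scavenger, in which BCl3 ionises the benzyl–oxygen bonds at −78 °C and pentamethylbenzene captures the benzyl cations, so that the methyl ethers, the alkyl acetate, the enal, the ring alkene (which hydrogenolysis would reduce) and both stereocentres should be untouched.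

Compound list
1 | (Z)-but-2-ene-1,4-diyl diacetate | CC(=O)OC/C=C\COC(C)=O | starting material
2 | (E)-but-2-enal (crotonaldehyde) | C/C=C/C=O | starting material
3 | (E)-4-oxobut-2-en-1-yl acetate | CC(=O)OC/C=C/C=O | intermediate
4 | 1-(benzyloxy)-4-(chloromethyl)-2-methoxybenzene | COc1cc(CCl)ccc1OCc1ccccc1 | starting material
5 | 2-[4-(benzyloxy)-3-methoxybenzyl]-4,4,5,5-tetramethyl-1,3,2-dioxaborolane | COc1cc(CB2OC(C)(C)C(C)(C)O2)ccc1OCc1ccccc1 | intermediate
6 | 4-(benzyloxy)-2-bromo-5-methoxybenzaldehyde | COc1cc(C=O)c(Br)cc1OCc1ccccc1 | starting material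
7 | 4-(benzyloxy)-2-[4-(benzyloxy)-3-methoxybenzyl]-5-methoxybenzaldehyde | COc1cc(C=O)c(Cc2ccc(OCc3ccccc3)c(OC)c2)cc1OCc1ccccc1 | intermediate
8 | (E,E)-hydroxy-o-quinodimethane photoenol of 7 (hydroxyl and aryl group both pointing outward), not isolated | O/C=C1\C=C(OC)C(OCc2ccccc2)=C/C1=C\c1ccc(OCc2ccccc2)c(OC)c1 | intermediate
9 | [(1S,2R,3S,4S)-7-(benzyloxy)-1-[4-(benzyloxy)-3-methoxyphenyl]-3-formyl-4-hydroxy-6-methoxy-1,2,3,4-tetrahydronaphthalen-2-yl]methyl acetate (endo adduct; C3 and C4 are erased on dehydration), not isolated | COc1cc([C@H]2c3cc(OCc4ccccc4)c(OC)cc3[C@@H](O)[C@@H](C=O)[C@@H]2COC(C)=O)ccc1OCc1ccccc1 | intermediate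
10 | [(1S,2R)-7-(benzyloxy)-1-[4-(benzyloxy)-3-methoxyphenyl]-3-formyl-6-methoxy-1,2-dihydronaphthalen-2-yl]methyl acetate | COc1cc([C@H]2c3cc(OCc4ccccc4)c(OC)cc3C=C(C=O)[C@@H]2COC(C)=O)ccc1OCc1ccccc1 | intermediate
11 | [(1S,2R)-3-formyl-7-hydroxy-1-(4-hydroxy-3-methoxyphenyl)-6-methoxy-1,2-dihydronaphthalen-2-yl]methyl acetate, trans at C1/C2 | COc1cc([C@H]2c3cc(O)c(OC)cc3C=C(C=O)[C@@H]2COC(C)=O)ccc1O | target

Total step count: 5. Longest linear sequence: 4 steps (4 → 5 → 7 → 10 → 11); step 1 runs in parallel.

Steps most likely to fail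

Step 4 (Proposed new method). The photoenol may be consumed by free enal, or by 6π-electrocyclisation onto the pendant aryl ring, faster than by the iminium ion, so ring B would form with poor enantio- or diastereocontrol. The product enal may also absorb the light and degrade. The fallback uses known chemistry, sets out from 7 and 3, and comes back at 10. The plain photoenolization/Diels–Alder reaction without amine (365 nm, degassed toluene, excess 3) should give the endo adduct as a racemate, that is 9 together with its mirror image ent-9 F1. Catalytic p-TsOH in toluene at 40 °C then dehydrates the pair. Preparative chiral-phase SFC separates 10 from its mirror image ent-10 F2.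

Step 5. Benzyl ether cleavage may be accompanied by loss of the acetate or of a methyl ether, or by Lewis-acid-triggered attack on the enal. The fallback moves the protecting-group change ahead of ring formation; it sets out from 7 and comes back at 11. Hydrogenolysis (H2, 10% Pd/C, EtOAc, 25 °C, stopped before the aldehyde is reduced) should give the bisphenol 4-hydroxy-2-(4-hydroxy-3-methoxybenzyl)-5-methoxybenzaldehyde F3. TBSCl and imidazole in DMF give the bis(tert-butyldimethylsilyl) ether F4. The conditions of step 4 with 3 then lead, through the photoenol F5 and the β-hydroxy aldehyde F6 (neither isolated), with loss of water, to the bis-silylated dihydronaphthalene F7. HF·pyridine in THF/pyridine at 0 °C frees both phenols and gives 11.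

Step 3. Transmetalation of the benzylboronate may be slower than its protodeboronation or homocoupling. The fallback inverts the polarity of the coupling; it sets out from 6 and comes back at 7. Miyaura borylation of 6 (B2pin2, Pd(dppf)Cl2, KOAc, 1,4-dioxane, 85 °C) should give the pinacol arylboronate F8, which is coupled with benzyl chloride 4 (Pd(PPh3)4, Na2CO3, DME/H2O, 80 °C) to give 7.

Further compounds
F1 | step 4 | ent-9, [(1R,2S,3R,4R)-7-(benzyloxy)-1-[4-(benzyloxy)-3-methoxyphenyl]-3-formyl-4-hydroxy-6-methoxy-1,2,3,4-tetrahydronaphthalen-2-yl]methyl acetate | COc1cc([C@@H]2c3cc(OCc4ccccc4)c(OC)cc3[C@H](O)[C@H](C=O)[C@H]2COC(C)=O)ccc1OCc1ccccc1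
F2 | step 4 | ent-10, [(1R,2S)-7-(benzyloxy)-1-[4-(benzyloxy)-3-methoxyphenyl]-3-formyl-6-methoxy-1,2-dihydronaphthalen-2-yl]methyl acetate | COc1cc([C@@H]2c3cc(OCc4ccccc4)c(OC)cc3C=C(C=O)[C@H]2COC(C)=O)ccc1OCc1ccccc1
F3 | step 5 | 4-hydroxy-2-(4-hydroxy-3-methoxybenzyl)-5-methoxybenzaldehyde | COc1cc(C=O)c(Cc2ccc(O)c(OC)c2)cc1O
F4 | step 5 | 4-(tert-butyldimethylsilyloxy)-2-[4-(tert-butyldimethylsilyloxy)-3-methoxybenzyl]-5-methoxybenzaldehyde | COc1cc(C=O)c(Cc2ccc(O[Si](C)(C)C(C)(C)C)c(OC)c2)cc1O[Si](C)(C)C(C)(C)C
F5 | step 5 | (E,E)-hydroxy-o-quinodimethane photoenol of F4, not isolated | O/C=C1\C=C(OC)C(O[Si](C)(C)C(C)(C)C)=C/C1=C\c1ccc(O[Si](C)(C)C(C)(C)C)c(OC)c1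
F6 | step 5 | [(1S,2R,3S,4S)-7-(tert-butyldimethylsilyloxy)-1-[4-(tert-butyldimethylsilyloxy)-3-methoxyphenyl]-3-formyl-4-hydroxy-6-methoxy-1,2,3,4-tetrahydronaphthalen-2-yl]methyl acetate, not isolated | COc1cc([C@H]2c3cc(O[Si](C)(C)C(C)(C)C)c(OC)cc3[C@@H](O)[C@@H](C=O)[C@@H]2COC(C)=O)ccc1O[Si](C)(C)C(C)(C)C
F7 | step 5 | [(1S,2R)-7-(tert-butyldimethylsilyloxy)-1-[4-(tert-butyldimethylsilyloxy)-3-methoxyphenyl]-3-formyl-6-methoxy-1,2-dihydronaphthalen-2-yl]methyl acetate | COc1cc([C@H]2c3cc(O[Si](C)(C)C(C)(C)C)c(OC)cc3C=C(C=O)[C@@H]2COC(C)=O)ccc1O[Si](C)(C)C(C)(C)C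
F8 | step 3 | 4-(benzyloxy)-5-methoxy-2-(4,4,5,5-tetramethyl-1,3,2-dioxaborolan-2-yl)benzaldehyde | COc1cc(C=O)c(B2OC(C)(C)C(C)(C)O2)cc1OCc1ccccc1
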